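## Retrosynthetic overview

1. Ring numbering used below: C1 ketone carbon, C2 oxirane carbon bearing farnesyl [(2E,6E)-3,7,11-trimethyldodeca-2,6,10-trien-1-yl], C3 oxirane CH, C4 carbinol carbon, C5 carbon bearing CH2O, C6 enone CH.
2. Target ⇒ ester C–O bond (made last) between the primary allylic alcohol of the epoxyquinol diol and an allyl-protected (R)-3-hydroxy-3-methylglutaric half ester derived from (R)-mevalonolactone.
3. Epoxyquinol diol ⇒ epoxyquinone (C4 carbonyl reduced under direction of the C5 hydroxymethyl) ⇒ hydroxymethyl quinone monoketal (oxirane, the second ring, closed across C2–C3 by tartrate-mediated nucleophilic epoxidation) ⇒ para-methoxyphenol (dearomatized with PhI(OAc)2/MeOH).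
4. para-Methoxyphenol ⇒ one-operation union of three components around the carbocycle (the first ring): an alkenyl(methoxy)carbene chromium complex (C4, C5, C6), farnesylacetylene (C2, C3) and a CO ligand (C1), forming C3–C4, C1–C2 and C1–C6.
5. Enabling feature: the six-membered carbocycle carries oxygen on C1 and C4 in a para relation, H on C3 and C6, and its two carbon side chains on C2 and C5; C1 can therefore be a CO ligand, C4 an alkoxycarbene carbon, C2–C3 a terminal alkyne and C5–C6 a 1-substituted vinyl group, the ring being built one oxidation level up as a phenol whose aromaticity the next step removes.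

Key step: step 4

Assumption: with L-DIPT the sodium tartrate/alkoxide aggregate of step 7 is taken to deliver the peroxide to the ring face that gives the (1R,6S) oxirane; should the sense be opposite, D-DIPT is used and nothing else changes.

## Route

Step 1
Reactants: 1 (2E,6E)-farnesyl bromide; 2 ethynylmagnesium bromide (excess)
Product: 3 (4E,8E)-5,9,13-trimethyltetradeca-4,8,12-trien-1-yne (farnesylacetylene)
Conditions: CuBr·SMe2 (cat.), THF, 0 °C to rt
Reagents that add atoms: none
Why: Copper-catalyzed allyl–alkynyl Grignard cross-coupling should give the skipped enyne by substitution at the primary allylic carbon (the γ-carbon is fully substituted), leaving both E olefins untouched.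

Step 2
Reactants: 4 2-bromoprop-2-en-1-ol
Product: 5 [(2-bromoprop-2-en-1-yl)oxy]tri(propan-2-yl)silane
Conditions: TIPSCl, imidazole, DMF, rt
Reagents that add atoms: triisopropylsilyl chloride, CC(C)[Si](Cl)(C(C)C)C(C)C
Why: Standard silylation of a primary alcohol; the bulky TIPS group is chosen because it should resist oxygen-to-carbon silyl migration in the vinyllithium of the next step.

Step 3
Reactants: 5 [(2-bromoprop-2-en-1-yl)oxy]tri(propan-2-yl)silane; 6 hexacarbonylchromium Cr(CO)6
Product: 9 pentacarbonyl{1-methoxy-2-[(triisopropylsilyloxy)methyl]prop-2-en-1-ylidene}chromium, via 2-lithioallyl silyl ether 7 (not isolated), via lithium acylpentacarbonylchromate 8 (not isolated)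
Conditions: t-BuLi (2 equiv), Et2O, −78 °C; Cr(CO)6, Et2O, −78 °C to 0 °C; Me3OBF4, CH2Cl2, 0 °C
Reagents that add atoms: trimethyloxonium tetrafluoroborate, C[O+](C)C.F[B-](F)(F)F
Why: Fischer carbene synthesis, in which bromine–lithium exchange, addition of the vinyllithium to a CO ligand and O-methylation of the acylmetalate by the hard oxonium salt should give the alkenyl(methoxy)carbene complex.

Step 4
Reactants: 9 pentacarbonyl{1-methoxy-2-[(triisopropylsilyloxy)methyl]prop-2-en-1-ylidene}chromium; 3 farnesylacetylene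
Product: 11 4-methoxy-2-[(2E,6E)-farnesyl]-5-[(triisopropylsilyloxy)methyl]phenol, via arene tricarbonylchromium complex 10 (not isolated)
Conditions: THF, 50 °C, argon; then air, Et2O, rt
Reagents that add atoms: none
Why: Loss of one CO from 9 lets the terminal alkyne of 3 bind to zerovalent chromium and insert into the Cr=C bond with its CH terminus joining the carbene carbon (C3–C4), the new carbene carbon C2 then couples with a CO ligand to an η4-vinylketene (C1–C2), and 6π electrocyclization onto the vinyl CH2 terminus (C1–C6) followed by enolization gives the phenol as its Cr(CO)3 complex 10, which air demetalates to 11. The closest known reaction type is the Dötz benzannulation itself, a [3+2+1] union of an alkenyl(alkoxy)carbene ligand, an alkyne and CO, for which 1-substituted vinyl carbenes and unactivated terminal alkynes are standard partners. The six-membered carbocycle is closed on the metal template by disrotatory 6π electrocyclic closure of the dienylketene that the two insertions assemble. No stereocenter is created, so only constitution has to be controlled. The step needs regioselective alkyne insertion, secured by the steric gap between H and the farnesyl group (the larger substituent ends next to the CO-derived carbon C1), and benzannulation in preference to cyclopentannulation, which the chromium center, the alkenyl carbene and THF as donor solvent favor. The skipped 1,4-enyne of 3 cannot divert the vinylcarbene into cyclopropanation, since only a bicyclo[1.1.0]butane could result, and the remote trisubstituted olefins should not bind competitively.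

Step 5
Reactants: 11 4-methoxy-2-[(2E,6E)-farnesyl]-5-[(triisopropylsilyloxy)methyl]phenol
Product: 12 4,4-dimethoxy-2-[(2E,6E)-farnesyl]-5-[(triisopropylsilyloxy)methyl]cyclohexa-2,5-dien-1-one
Conditions: PhI(OAc)2, MeOH, 0 °C
Reagents that add atoms: methanol, CO
Why: Oxidative dearomatization of a para-methoxyphenol by the trivalent iodine reagent, with methanol trapping the cationic intermediate at the methoxy-bearing para carbon, should place the ketal at C4 and the ketone at C1 exactly as the key step encoded, the isolated olefins being inert.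

Step 6
Reactants: 12 4,4-dimethoxy-2-[(2E,6E)-farnesyl]-5-[(triisopropylsilyloxy)methyl]cyclohexa-2,5-dien-1-one
Product: 13 5-(hydroxymethyl)-4,4-dimethoxy-2-[(2E,6E)-farnesyl]cyclohexa-2,5-dien-1-one
Conditions: Bu4NF, AcOH, THF, 0 °C to rt
Reagents that add atoms: none
Why: Fluoride-mediated cleavage of the primary silyl ether, buffered with acetic acid to spare the dienone, should free the hydroxymethyl group that directs the next step.

Step 7
Reactants: 13 5-(hydroxymethyl)-4,4-dimethoxy-2-[(2E,6E)-farnesyl]cyclohexa-2,5-dien-1-one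
Product: 14 (1R,6S)-4-(hydroxymethyl)-5,5-dimethoxy-1-[(2E,6E)-farnesyl]-7-oxabicyclo[4.1.0]hept-3-en-2-one
Conditions: Ph3COOH, NaN(SiMe3)2, L-DIPT, 4 Å molecular sieves, toluene, −50 °C
Reagents that add atoms: trityl hydroperoxide, OOC(c1ccccc1)(c1ccccc1)c1ccccc1
Why: Tartrate-mediated Weitz–Scheffer epoxidation, in which the sodium alkoxide of the C5 hydroxymethyl group, the sodium tartrate and the trityl peroxide form one chiral aggregate that should add the peroxide to C3 (the only unsubstituted β-carbon) and close the oxirane onto C2 from one face, setting both oxirane stereocenters (cis fusion by necessity, absolute sense from the tartrate) while the farnesyl olefins ignore a nucleophilic oxidant.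

Step 8
Reactants: 14 (1R,6S)-4-(hydroxymethyl)-5,5-dimethoxy-1-[(2E,6E)-farnesyl]-7-oxabicyclo[4.1.0]hept-3-en-2-one
Product: 15 (1R,6S)-4-(hydroxymethyl)-1-[(2E,6E)-farnesyl]-7-oxabicyclo[4.1.0]hept-3-ene-2,5-dione
Conditions: aq. HF (48%), MeCN, 0 °C to rt
Reagents that add atoms: water, O
Why: Acid-catalyzed ketal hydrolysis should unveil the C4 ketone under conditions mild enough for the trisubstituted olefins and the oxirane, whose two stereocenters cannot epimerize because the ring fusion must stay cis.

Step 9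
Reactants: 15 (1R,6S)-4-(hydroxymethyl)-1-[(2E,6E)-farnesyl]-7-oxabicyclo[4.1.0]hept-3-ene-2,5-dione
Product: 16 (1R,5R,6R)-5-hydroxy-4-(hydroxymethyl)-1-[(2E,6E)-farnesyl]-7-oxabicyclo[4.1.0]hept-3-en-2-one
Conditions: Me4NBH(OAc)3, AcOH/MeCN, −30 °C
Reagents that add atoms: none
Why: Evans–Saksena directed reduction, in which the alkoxyborohydride formed on the C5 hydroxymethyl oxygen can reach only the adjacent C4 carbonyl (six-membered transition state, C1 lies trans across the C5=C6 bond) and should deliver hydride anti to the oxirane oxygen (Felkin-type and less hindered), placing the new C4 hydroxyl syn to the oxirane.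

Step 10
Reactants: 17 (R)-mevalonolactone
Product: 19 prop-2-en-1-yl (3R)-3,5-dihydroxy-3-methylpentanoate, via potassium mevalonate 18 (not isolated)
Conditions: KOH (1.0 equiv), H2O, rt, then evaporation; allyl bromide, DMF, rt
Reagents that add atoms: potassium hydroxide, [K+].[OH-]; allyl bromide, C=CCBr
Why: Lactone saponification followed by SN2 O-alkylation of the carboxylate should give the open-chain allyl ester without touching the quaternary carbinol stereocenter.

Step 11
Reactants: 19 prop-2-en-1-yl (3R)-3,5-dihydroxy-3-methylpentanoate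
Product: 20 (3R)-3-hydroxy-3-methyl-5-oxo-5-(prop-2-en-1-yloxy)pentanoic acid
Conditions: TEMPO (cat.), PhI(OAc)2, MeCN/pH 7 phosphate buffer, 0 °C to rt
Reagents that add atoms: water, O
Why: Oxoammonium-mediated oxidation of the primary alcohol through the aldehyde hydrate to the acid should leave the tertiary alcohol and the allyl ester alone, so the two arms of the hydroxymethylglutarate are differentiated with the configuration inherited from mevalonolactone.

Step 12
Reactants: 16 (1R,5R,6R)-5-hydroxy-4-(hydroxymethyl)-1-[(2E,6E)-farnesyl]-7-oxabicyclo[4.1.0]hept-3-en-2-one; 20 (3R)-3-hydroxy-3-methyl-5-oxo-5-(prop-2-en-1-yloxy)pentanoic acid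
Product: 21 {(1R,2R,6R)-2-hydroxy-5-oxo-6-[(2E,6E)-farnesyl]-7-oxabicyclo[4.1.0]hept-3-en-3-yl}methyl prop-2-en-1-yl (3S)-3-hydroxy-3-methylpentanedioate
Conditions: DIC, DMAP (cat.), CH2Cl2, 0 °C
Reagents that add atoms: none
Why: Steglich esterification should acylate the primary allylic alcohol much faster than the hindered secondary C4 hydroxyl flanked by the oxirane, and the tertiary hydroxyl of the acid is unreactive.

Step 13
Reactants: 21 {(1R,2R,6R)-2-hydroxy-5-oxo-6-[(2E,6E)-farnesyl]-7-oxabicyclo[4.1.0]hept-3-en-3-yl}methyl prop-2-en-1-yl (3S)-3-hydroxy-3-methylpentanedioate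
Product: 22 (3S)-3-hydroxy-5-{[(1R,2R,6R)-2-hydroxy-5-oxo-6-[(2E,6E)-farnesyl]-7-oxabicyclo[4.1.0]hept-3-en-3-yl]methoxy}-3-methyl-5-oxopentanoic acid (CNP0134663.2)
Conditions: Pd(PPh3)4 (cat.), N-methylaniline, THF, 0 °C to rt
Reagents that add atoms: none
Why: Tsuji–Trost-type deallylation, in which zerovalent palladium should ionize the unhindered allyl ester far faster than the trisubstituted, enone-conjugated allylic ester of the core, with the weakly basic aniline trapping the π-allyl complex without attacking the epoxy enone.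

## Compound list

1 | (2E,6E)-farnesyl bromide | CC(C)=CCC/C(C)=C/CC/C(C)=C/CBr | starting material
2 | ethynylmagnesium bromide | C#C[Mg]Br | starting material
3 | (4E,8E)-5,9,13-trimethyltetradeca-4,8,12-trien-1-yne | CC(C)=CCC/C(C)=C/CC/C(C)=C/CC#C | intermediate
4 | 2-bromoprop-2-en-1-ol | OCC(Br)=C | starting material
5 | [(2-bromoprop-2-en-1-yl)oxy]tri(propan-2-yl)silane | C=C(Br)CO[Si](C(C)C)(C(C)C)C(C)C | intermediate
6 | hexacarbonylchromium Cr(CO)6 | O=C=[Cr](=C=O)(=C=O)(=C=O)(=C=O)=C=O | starting material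
7 | {3-[(triisopropylsilyl)oxy]prop-1-en-2-yl}lithium | [Li]C(=C)CO[Si](C(C)C)(C(C)C)C(C)C | intermediate
8 | lithium pentacarbonyl{2-[(triisopropylsilyloxy)methyl]prop-2-enoyl}chromate | [Li+].[O-]C(C(=C)CO[Si](C(C)C)(C(C)C)C(C)C)=[Cr](=C=O)(=C=O)(=C=O)(=C=O)=C=O | intermediate
9 | pentacarbonyl{1-methoxy-2-[(triisopropylsilyloxy)methyl]prop-2-en-1-ylidene}chromium | COC(C(=C)CO[Si](C(C)C)(C(C)C)C(C)C)=[Cr](=C=O)(=C=O)(=C=O)(=C=O)=C=O | intermediate
10 | tricarbonyl(η6-arene)chromium complex of phenol 11 | CC(C)=CCC/C(C)=C/CC/C(C)=C/Cc1cc(OC)c(CO[Si](C(C)C)(C(C)C)C(C)C)cc1O.O=C=[Cr](=C=O)=C=O | intermediate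
11 | 4-methoxy-2-[(2E,6E)-farnesyl]-5-[(triisopropylsilyloxy)methyl]phenol | CC(C)=CCC/C(C)=C/CC/C(C)=C/Cc1cc(OC)c(CO[Si](C(C)C)(C(C)C)C(C)C)cc1O | intermediate
12 | 4,4-dimethoxy-2-[(2E,6E)-farnesyl]-5-[(triisopropylsilyloxy)methyl]cyclohexa-2,5-dien-1-one | CC(C)=CCC/C(C)=C/CC/C(C)=C/CC1=CC(OC)(OC)C(CO[Si](C(C)C)(C(C)C)C(C)C)=CC1=O | intermediate
13 | 5-(hydroxymethyl)-4,4-dimethoxy-2-[(2E,6E)-farnesyl]cyclohexa-2,5-dien-1-one | CC(C)=CCC/C(C)=C/CC/C(C)=C/CC1=CC(OC)(OC)C(CO)=CC1=O | intermediate
14 | (1R,6S)-4-(hydroxymethyl)-5,5-dimethoxy-1-[(2E,6E)-farnesyl]-7-oxabicyclo[4.1.0]hept-3-en-2-one | CC(C)=CCC/C(C)=C/CC/C(C)=C/C[C@@]12O[C@@H]1C(OC)(OC)C(CO)=CC2=O | intermediate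
15 | (1R,6S)-4-(hydroxymethyl)-1-[(2E,6E)-farnesyl]-7-oxabicyclo[4.1.0]hept-3-ene-2,5-dione | CC(C)=CCC/C(C)=C/CC/C(C)=C/C[C@@]12O[C@@H]1C(=O)C(CO)=CC2=O | intermediate
16 | (1R,5R,6R)-5-hydroxy-4-(hydroxymethyl)-1-[(2E,6E)-farnesyl]-7-oxabicyclo[4.1.0]hept-3-en-2-one | CC(C)=CCC/C(C)=C/CC/C(C)=C/C[C@@]12O[C@@H]1[C@H](O)C(CO)=CC2=O | intermediate
17 | (R)-mevalonolactone | C[C@@]1(O)CCOC(=O)C1 | starting material
18 | potassium (3R)-3,5-dihydroxy-3-methylpentanoate | [K+].[O-]C(=O)C[C@](C)(O)CCO | intermediate
19 | prop-2-en-1-yl (3R)-3,5-dihydroxy-3-methylpentanoate | OCC[C@@](C)(O)CC(=O)OCC=C | intermediate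
20 | (3R)-3-hydroxy-3-methyl-5-oxo-5-(prop-2-en-1-yloxy)pentanoic acid | OC(=O)C[C@@](C)(O)CC(=O)OCC=C | intermediate
21 | {(1R,2R,6R)-2-hydroxy-5-oxo-6-[(2E,6E)-farnesyl]-7-oxabicyclo[4.1.0]hept-3-en-3-yl}methyl prop-2-en-1-yl (3S)-3-hydroxy-3-methylpentanedioate | CC(C)=CCC/C(C)=C/CC/C(C)=C/C[C@@]12O[C@@H]1[C@H](O)C(COC(=O)C[C@@](C)(O)CC(=O)OCC=C)=CC2=O | intermediate
22 | (3S)-3-hydroxy-5-{[(1R,2R,6R)-2-hydroxy-5-oxo-6-[(2E,6E)-farnesyl]-7-oxabicyclo[4.1.0]hept-3-en-3-yl]methoxy}-3-methyl-5-oxopentanoic acid | CC(C)=CCC/C(C)=C/CC/C(C)=C/C[C@@]12O[C@@H]1[C@H](O)C(COC(=O)C[C@@](C)(O)CC(=O)O)=CC2=O | target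

## Step count and risks

Total step count: 13. Longest linear sequence: 10 steps (4 → 5 → 9 → 11 → 12 → 13 → 14 → 15 → 16 → 21 → 22).

Steps most likely to fail:

1. Step 4. What may go wrong: after alkyne insertion the vinylcarbene may close without taking up CO (cyclopentannulation), or the electron-rich phenol may be over-oxidized or cyclize onto the nearest farnesyl olefin during demetalation. Fallback (gives up the three-component ring assembly and uses a preformed arene): it sets out from 1 and comes back at 13. The sodium phenoxide of commercial 5-hydroxy-2-methoxybenzaldehyde (NaH, toluene) is C-alkylated by 1 at the free ortho position para to the formyl group to give 5-hydroxy-2-methoxy-4-[(2E,6E)-farnesyl]benzaldehyde F1. NaBH4 in MeOH reduces the aldehyde to 5-(hydroxymethyl)-4-methoxy-2-[(2E,6E)-farnesyl]phenol F2. PhI(OAc)2 in MeOH then dearomatizes F2 directly to 13, so steps 5 and 6 are not needed.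

2. Step 7. What may go wrong: insufficient or reversed facial discrimination by the tartrate aggregate, or slow oxirane closure, because the α-carbon of the reacting enone carries the farnesyl group. Fallback (covalent chiral auxiliary with separation of diastereomers in place of reagent control): it sets out from 13 and comes back at 15. Transketalization of 13 with (2R,4R)-pentane-2,4-diol (PPTS, benzene, removal of MeOH) gives 5-(hydroxymethyl)-2-[(2E,6E)-farnesyl]cyclohexa-2,5-diene-1,4-dione 4-[(2R,4R)-pentane-2,4-diyl ketal] F3. Nucleophilic epoxidation (t-BuOOH, DBU, CH2Cl2) and chromatographic separation give (1R,6S)-4-(hydroxymethyl)-1-[(2E,6E)-farnesyl]-7-oxabicyclo[4.1.0]hept-3-ene-2,5-dione 5-[(2R,4R)-pentane-2,4-diyl ketal] F4 (the antipodal diol is used if the facial bias runs the wrong way). Aqueous HF in MeCN hydrolyzes F4 to 15.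

3. Step 9. What may go wrong: hydride delivery to the face syn to the oxirane, or incomplete alkoxy exchange on boron so that reduction stalls or strays to C1. Fallback (steric and electronic substrate control on a protected alcohol in place of intramolecular delivery): it sets out from 15 and comes back at 16. Silylation (TBSCl, imidazole, CH2Cl2) gives (1R,6S)-4-[(tert-butyldimethylsilyloxy)methyl]-1-[(2E,6E)-farnesyl]-7-oxabicyclo[4.1.0]hept-3-ene-2,5-dione F5. Luche reduction (NaBH4, CeCl3·7H2O, MeOH, −78 °C) should attack the more electrophilic C4 carbonyl, which is not shielded by the farnesyl-bearing quaternary carbon, anti to the oxirane, giving (1R,5R,6R)-4-[(tert-butyldimethylsilyloxy)methyl]-5-hydroxy-1-[(2E,6E)-farnesyl]-7-oxabicyclo[4.1.0]hept-3-en-2-one F6. HF·pyridine in THF then removes the silyl group to give 16.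

## Further compounds

F1 | step 4 | 5-hydroxy-2-methoxy-4-[(2E,6E)-farnesyl]benzaldehyde | CC(C)=CCC/C(C)=C/CC/C(C)=C/Cc1cc(OC)c(C=O)cc1O
F2 | step 4 | 5-(hydroxymethyl)-4-methoxy-2-[(2E,6E)-farnesyl]phenol | CC(C)=CCC/C(C)=C/CC/C(C)=C/Cc1cc(OC)c(CO)cc1O
F3 | step 7 | 5-(hydroxymethyl)-2-[(2E,6E)-farnesyl]cyclohexa-2,5-diene-1,4-dione 4-[(2R,4R)-pentane-2,4-diyl ketal] | CC(C)=CCC/C(C)=C/CC/C(C)=C/CC1=CC2(O[C@H](C)C[C@@H](C)O2)C(CO)=CC1=O
F4 | step 7 | (1R,6S)-4-(hydroxymethyl)-1-[(2E,6E)-farnesyl]-7-oxabicyclo[4.1.0]hept-3-ene-2,5-dione 5-[(2R,4R)-pentane-2,4-diyl ketal] | CC(C)=CCC/C(C)=C/CC/C(C)=C/C[C@@]12O[C@@H]1C3(O[C@H](C)C[C@@H](C)O3)C(CO)=CC2=O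
F5 | step 9 | (1R,6S)-4-[(tert-butyldimethylsilyloxy)methyl]-1-[(2E,6E)-farnesyl]-7-oxabicyclo[4.1.0]hept-3-ene-2,5-dione | CC(C)=CCC/C(C)=C/CC/C(C)=C/C[C@@]12O[C@@H]1C(=O)C(CO[Si](C)(C)C(C)(C)C)=CC2=O
F6 | step 9 | (1R,5R,6R)-4-[(tert-butyldimethylsilyloxy)methyl]-5-hydroxy-1-[(2E,6E)-farnesyl]-7-oxabicyclo[4.1.0]hept-3-en-2-one | CC(C)=CCC/C(C)=C/CC/C(C)=C/C[C@@]12O[C@@H]1[C@H](O)C(CO[Si](C)(C)C(C)(C)C)=CC2=O
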